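In the winter run product climbs at 0.00567 /min, as a fraction of the charge, from 4.00 min to 10.0 min, but at 0.0187 /min from 20.0 min to 30.0 min, faster, with the same enzyme charge. So the rate follows the stock of substrate steeply, and I build the flask on that.

| setting | winter | midnight | autumn | north-west | south | north-east |
|---|---|---|---|---|---|---|
| substrate | 48 mM (in portions, 3) | 48 mM (in portions, 3) | 48 mM (in portions, 3) | 48 mM (in portions, 3) | 48 mM (in portions, 3) | 48 mM (in portions, 3) |
| enzyme | 0.79 µM | 2.2 µM | 5.6 µM | 0.80 µM | 2.0 µM | 6.0 µM |
| remark | run made earlier; portions every 12 min | run made earlier; portions every 12 min | run made earlier; portions every 12 min | the portions of substrate follow each other after 12 min, the first at the start | the portions of substrate follow each other after 12 min, the first at the start | the portions of substrate follow each other after 12 min, the first at the start |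
| time |  |  |  | 40 min | 40 min | 40 min |

| run | time / min | product / % |
|---|---|---|
| winter | 4.00 | 2.3 |
| winter | 10.0 | 5.7 |
| winter | 20.0 | 18.8 |
| winter | 30.0 | 37.5 |
| winter | 40.0 | 53.1 |
| midnight | 3.00 | 5.4 |
| midnight | 6.00 | 8.3 |
| midnight | 12.0 | 13.4 |
| midnight | 20.0 | 36.9 |
| midnight | 40.0 | 74.3 |
| autumn | 4.00 | 12.5 |
| autumn | 10.0 | 20.9 |
| autumn | 20.0 | 50.0 |
| autumn | 30.0 | 79.7 |
| autumn | 40.0 | 87.9 |

(scatter of a reading: 1 percentage point)

- "hardly changes" means that all values lie within two and a half points (for a concentration: within two and a half percent of the largest)

- amount of product at the end, in percent of the substrate charged for north-west, south, north-east, in this order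
- the course of these numbers from the first flask to the last (rises, then falls / hardly changes / falls, then rises / rises all the way / falls all the way)

First I take the main step alone, after the last portion has gone in at 24.0 min. Let s be the substrate left as a fraction of the charge, u its reciprocal, and E the enzyme concentration. If the rate goes as E times the square of s (second order in substrate), u climbs in a straight line. The last two winter readings give its slope:

g = rise of u / (E × elapsed time) = 0.0674 /min/µM

This rise of u per minute and per µM of enzyme is the reciprocal gain. Autumn, read the same way, gives 0.0596 /min/µM. I carry the winter value, since a reading's 1 percentage point moves u less in the winter run.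

Next I add the feed, one portion per interval, which averages F = 0.0278 /min as a fraction of the charge. The enzyme keeps pace with it at the crossing s*, the square root of F/(g·E):

north-west: 71.8%
north-east: 26.2%

Below s* the feed outruns the enzyme and above it the enzyme gains on the feed, so I expect north-east to hold a lower stock than north-west when the last portion lands.

Last comes the step to the new flasks. Each sits beside an old one, so I shift the old final u by g × (change in E) × T, where T = 16.0 min is the tail. My product at the end is then:

north-west, from winter: 53.3%
south, from midnight: 72.8%
north-east, from autumn: 88.5%

These lines ignore the shifted stock at the last portion, so they lean towards the old flasks.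

The forecast gives 53.4%, 72.5% and 88.6%, and its course rises all the way: “The new flasks sit almost on the old ones, so I interpolate in ln E.” Its south lies 0.30 points below mine.

The flasks give 53.9%, 76.0% and 90.4%, and the course rises all the way.

    substrate + enzyme → product + enzyme, rate k1*[substrate]^2*[enzyme]/(1 + ([substrate]/Kh1)^2) (48.0 mM, k = 31000 /M²/s)

Let σ be s just after the last portion, and τ, the clearing time, the reciprocal of g·E·σ. North-west has σ = 75.7% and τ = 24.5 min, longer than the tail, while south has σ = 60.0% and τ = 12.4 min, shorter than the tail. Adding g·E·T to the reciprocal of σ gives 45.8% of substrate in north-west, where 46% stands at 40.0 min, and 26.2% in south, where 24% stands.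

The numbers in the tables were generated by integration with constants of no real substance; noise was put on by code.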